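**Plan**

- Retrosynthesis: the 7-OH is masked as a benzyl ether, the C2=C3 double bond is taken back to the isoflavanone, and ring C (pyranone) is opened at C2–C3.
- This cut is open because C2 is a CH held between O1 and C3: it can start as the carbon of a methoxy group ortho to the ketone on ring A (benzo), with C3 as a carbene carbon that already carries ring B (trimethoxyphenyl).
- The diazo carbon goes back to the CH2 of a deoxybenzoin, cut at C4–C4a into a benzyl-protected 1,2,4-trioxygenated benzene (from 2,5-dimethoxybenzaldehyde by aldehyde-to-phenol oxidation) and 3,4,5-trimethoxyphenylacetic acid.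
- Forward: ring A is oxidised and benzylated, rings A and B are joined through C4 by acylation, C3 is turned into the diazo carbon, ring C closes by carbene C–H insertion, then dehydrogenation and debenzylation.
- Stereochemistry: the target has none; C3 of the isoflavanone forms as a racemate and becomes sp2 on dehydrogenation.

Key step: step 5

Remark on the chemistry: atom numbers follow the chromen-4-one skeleton; because the target is achiral, the insertion is run with an achiral catalyst and no enantiocontrol is sought.

**Route**

Step 1
Reactants: 1 2,5-dimethoxybenzaldehyde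
Product: 3 2,5-dimethoxyphenol, via 2,5-dimethoxyphenyl formate 2 (not isolated)
Conditions: mCPBA, CH2Cl2, 0 °C to rt; aq NaHCO3 wash; then K2CO3 (cat.), MeOH, rt
Reagents that add atoms: mCPBA (3-chloroperbenzoic acid), OOC(=O)c1cccc(Cl)c1
Why: Baeyer–Villiger (Dakin-type) oxidation, in which the peracid adds to the aldehyde and the electron-rich dimethoxyphenyl group migrates to oxygen to give formate 2, whose mild methanolysis frees the phenol.

Step 2
Reactants: 3 2,5-dimethoxyphenol; 4 benzyl bromide
Product: 5 2-(benzyloxy)-1,4-dimethoxybenzene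
Conditions: K2CO3, DMF, rt
Reagents that add atoms: benzyl bromide (4), BrCc1ccccc1
Why: Williamson ether synthesis, the phenoxide displacing bromide from the benzylic halide by SN2, which installs a protecting group that tolerates the later base, carbene and oxidation steps and can be removed without touching methyl ethers.

Step 3
Reactants: 5 2-(benzyloxy)-1,4-dimethoxybenzene; 6 2-(3,4,5-trimethoxyphenyl)acetic acid
Product: 8 1-[4-(benzyloxy)-2,5-dimethoxyphenyl]-2-(3,4,5-trimethoxyphenyl)ethan-1-one, via mixed anhydride 7 (not isolated)
Conditions: TFAA, H3PO4 (85%, cat.), CH2Cl2, 0 °C to rt (5 in slight excess)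
Reagents that add atoms: none
Why: Friedel–Crafts acylation in which TFAA turns 6 into mixed anhydride 7, whose acyl carbon attacks 5 para to the benzyloxy group and ortho to a methoxy group, the most activated unhindered site of the ring (the position between two oxygens is blocked and the third is activated by one oxygen only), with loss of trifluoroacetic acid.

Step 4
Reactants: 8 1-[4-(benzyloxy)-2,5-dimethoxyphenyl]-2-(3,4,5-trimethoxyphenyl)ethan-1-one
Product: 9 1-[4-(benzyloxy)-2,5-dimethoxyphenyl]-2-diazo-2-(3,4,5-trimethoxyphenyl)ethan-1-one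
Conditions: 4-acetamidobenzenesulfonyl azide, DBU, MeCN, 0 °C to rt
Reagents that add atoms: 4-acetamidobenzenesulfonyl azide, CC(=O)Nc1ccc(cc1)S(=O)(=O)N=[N+]=[N-]
Why: Regitz diazo transfer, in which DBU deprotonates the CH2 flanked by the ketone and ring B, the enolate attacks the terminal nitrogen of the sulfonyl azide and the adduct fragments to the diazo ketone and the sulfonamide.

Step 5
Reactants: 9 1-[4-(benzyloxy)-2,5-dimethoxyphenyl]-2-diazo-2-(3,4,5-trimethoxyphenyl)ethan-1-one
Product: 10 racemic 7-(benzyloxy)-6-methoxy-3-(3,4,5-trimethoxyphenyl)chroman-4-one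
Conditions: Rh2(O2CCPh3)4 (1 mol %), 4 Å MS, CH2Cl2, 40 °C, slow addition of 9
Reagents that add atoms: none
Why: Rh2(O2CCPh3)4 expels N2 from 9 to give an electrophilic rhodium carbene at C3 that carries ring B as donor and the aroyl group as acceptor and has no β-hydrogen, so a 1,2-hydride shift is excluded. The carbene inserts, through a concerted three-centre transition state with hydride-transfer character, into a C–H bond of the methoxy group ortho to the ketone, a bond activated by the adjacent oxygen lone pair, and so forms C2–C3. The closest known reaction type is the dirhodium-catalysed intramolecular C–H insertion next to an ether oxygen that turns 2-alkoxyaryl diazo ketones into chroman-4-ones, together with the known insertion of aryl-substituted rhodium carbenes into the primary C–H bonds of methyl ethers. Ring C closes as a six-membered ring by 1,6-insertion (C3, C4, C4a, C8a, O1 and the former methyl carbon as C2), and the future 6-methoxy and 7-benzyloxy groups, meta and para to the ketone, cannot reach the carbene. C3 becomes a stereocentre that no element controls (achiral catalyst, racemate), which is accepted because step 6 removes it. The selectivity needed is C–H insertion over oxonium ylide formation at the same oxygen and over carbene dimerisation: the oxygen lone pair is delocalised into the aryl ketone, a methyl oxonium ylide has no good migrating group and can revert, the bulky triphenylacetate ligands favour insertion, and slow addition keeps the diazo concentration low.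

Step 6
Reactants: 10 racemic 7-(benzyloxy)-6-methoxy-3-(3,4,5-trimethoxyphenyl)chroman-4-one
Product: 11 7-(benzyloxy)-6-methoxy-3-(3,4,5-trimethoxyphenyl)-4H-chromen-4-one
Conditions: DDQ, 1,4-dioxane, 100 °C
Reagents that add atoms: none
Why: DDQ dehydrogenation of an isoflavanone to an isoflavone, by hydride abstraction at C2 of the enol (cation stabilised by O1) and loss of a proton, which places C2=C3 in conjugation with the ketone and ring B while the benzyl ether of an unactivated phenyl ring is not oxidised.

Step 7
Reactants: 11 7-(benzyloxy)-6-methoxy-3-(3,4,5-trimethoxyphenyl)-4H-chromen-4-one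
Product: 12 7-hydroxy-6-methoxy-3-(3,4,5-trimethoxyphenyl)-4H-chromen-4-one
Conditions: BCl3, pentamethylbenzene, CH2Cl2, −78 °C; aqueous work-up
Reagents that add atoms: none
Why: Lewis acid-mediated cleavage of an aryl benzyl ether, in which BCl3 coordinates the ether oxygen and the benzyl cation is trapped by pentamethylbenzene in a Friedel–Crafts alkylation, so the electron-rich rings are not benzylated, and at −78 °C the aryl methyl ethers, none of which is chelated to the C4 carbonyl, should stay intact.

**Compound list**

1 | 2,5-dimethoxybenzaldehyde | COc1ccc(OC)c(C=O)c1 | starting material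
2 | 2,5-dimethoxyphenyl formate | COc1ccc(OC)c(OC=O)c1 | intermediate (not isolated)
3 | 2,5-dimethoxyphenol | COc1ccc(OC)c(O)c1 | intermediate
4 | benzyl bromide | BrCc1ccccc1 | starting material
5 | 2-(benzyloxy)-1,4-dimethoxybenzene | COc1ccc(OC)c(OCc2ccccc2)c1 | intermediate
6 | 2-(3,4,5-trimethoxyphenyl)acetic acid | COc1cc(CC(=O)O)cc(OC)c1OC | starting material
7 | 2-(3,4,5-trimethoxyphenyl)acetic trifluoroacetic anhydride (mixed anhydride) | COc1cc(CC(=O)OC(=O)C(F)(F)F)cc(OC)c1OC | intermediate (not isolated)
8 | 1-[4-(benzyloxy)-2,5-dimethoxyphenyl]-2-(3,4,5-trimethoxyphenyl)ethan-1-one | COc1cc(C(=O)Cc2cc(OC)c(OC)c(OC)c2)c(OC)cc1OCc1ccccc1 | intermediate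
9 | 1-[4-(benzyloxy)-2,5-dimethoxyphenyl]-2-diazo-2-(3,4,5-trimethoxyphenyl)ethan-1-one | COc1cc(C(=O)C(=[N+]=[N-])c2cc(OC)c(OC)c(OC)c2)c(OC)cc1OCc1ccccc1 | intermediate
10 | racemic 7-(benzyloxy)-6-methoxy-3-(3,4,5-trimethoxyphenyl)chroman-4-one | COc1cc2C(=O)C(c3cc(OC)c(OC)c(OC)c3)COc2cc1OCc1ccccc1 | intermediate
11 | 7-(benzyloxy)-6-methoxy-3-(3,4,5-trimethoxyphenyl)-4H-chromen-4-one | COc1cc2c(=O)c(-c3cc(OC)c(OC)c(OC)c3)coc2cc1OCc1ccccc1 | intermediate
12 | 7-hydroxy-6-methoxy-3-(3,4,5-trimethoxyphenyl)-4H-chromen-4-one | COc1cc2c(=O)c(-c3cc(OC)c(OC)c(OC)c3)coc2cc1O | target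

**Step count and risks**

Total steps: 7. Longest linear sequence: 7 steps (1 to 12); 4 and 6 are purchased and enter in steps 2 and 3.

Steps most likely to fail:

Step 5. The carbene may be captured by the lone pair of the methoxy oxygen instead of its C–H bond, the oxonium ylide then collapsing by methyl migration or demethylation to a five-membered ring, or the slow primary C–H insertion may be outrun by carbene dimerisation. The fallback sets out from 8 and comes back at 11, replacing steps 4 to 6 by the classical deoxybenzoin ring closure, in which C2 comes from a formamide acetal. Chelation-controlled removal of the methyl group ortho to the ketone with MgI2·OEt2 (toluene, 80 °C) should give 1-[4-(benzyloxy)-2-hydroxy-5-methoxyphenyl]-2-(3,4,5-trimethoxyphenyl)ethan-1-one F1. Heating F1 with N,N-dimethylformamide dimethyl acetal (COC(OC)N(C)C, toluene, 100 °C) should give the enaminone 1-[4-(benzyloxy)-2-hydroxy-5-methoxyphenyl]-3-(dimethylamino)-2-(3,4,5-trimethoxyphenyl)prop-2-en-1-one F2, which closes by conjugate addition of the phenol and loss of dimethylamine to 11.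

Step 3. Trifluoroacetic acid may cause loss or migration of the benzyl group, and the mixed anhydride may acylate the electron-rich ring B of another molecule of itself instead of 5. The fallback sets out from 5 and comes back at 8 without an acidic acylation. Vilsmeier–Haack formylation of 5 (POCl3, DMF, 0 to 60 °C; aq NaOAc), para to the benzyloxy group, should give 4-(benzyloxy)-2,5-dimethoxybenzaldehyde F3. Purchased 5-(chloromethyl)-1,2,3-trimethoxybenzene (COc1cc(CCl)cc(OC)c1OC) and Mg turnings in THF give (3,4,5-trimethoxybenzyl)magnesium chloride F4, which adds to F3 to give racemic 1-[4-(benzyloxy)-2,5-dimethoxyphenyl]-2-(3,4,5-trimethoxyphenyl)ethan-1-ol F5. Oxidation of F5 with Dess–Martin periodinane (NaHCO3, CH2Cl2, rt) gives 8.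

Step 6. Hydride abstraction from the isoflavanone may be sluggish, and prolonged heating with DDQ may instead oxidise the benzylic CH2 of the ether or the electron-rich rings. The fallback sets out from 10 and comes back at 11 by selenoxide elimination. Deprotonation at C3 with LiN(SiMe3)2 (THF, −78 °C) and trapping with PhSeBr should give racemic 7-(benzyloxy)-6-methoxy-3-(phenylselanyl)-3-(3,4,5-trimethoxyphenyl)chroman-4-one F6. Oxidation with H2O2 (CH2Cl2, 0 °C to rt) gives the selenoxide 7-(benzyloxy)-6-methoxy-3-(phenylseleninyl)-3-(3,4,5-trimethoxyphenyl)chroman-4-one F7, whose syn-elimination can only take a hydrogen from C2 and so gives 11.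

**Further compounds**

F1 | step 5 | 1-[4-(benzyloxy)-2-hydroxy-5-methoxyphenyl]-2-(3,4,5-trimethoxyphenyl)ethan-1-one | COc1cc(C(=O)Cc2cc(OC)c(OC)c(OC)c2)c(O)cc1OCc1ccccc1
F2 | step 5 | 1-[4-(benzyloxy)-2-hydroxy-5-methoxyphenyl]-3-(dimethylamino)-2-(3,4,5-trimethoxyphenyl)prop-2-en-1-one (alkene geometry not fixed, of no consequence) | COc1cc(C(=O)C(=CN(C)C)c2cc(OC)c(OC)c(OC)c2)c(O)cc1OCc1ccccc1
F3 | step 3 | 4-(benzyloxy)-2,5-dimethoxybenzaldehyde | COc1cc(C=O)c(OC)cc1OCc1ccccc1
F4 | step 3 | (3,4,5-trimethoxybenzyl)magnesium chloride | COc1cc(C[Mg]Cl)cc(OC)c1OC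
F5 | step 3 | racemic 1-[4-(benzyloxy)-2,5-dimethoxyphenyl]-2-(3,4,5-trimethoxyphenyl)ethan-1-ol | COc1cc(C(O)Cc2cc(OC)c(OC)c(OC)c2)c(OC)cc1OCc1ccccc1
F6 | step 6 | racemic 7-(benzyloxy)-6-methoxy-3-(phenylselanyl)-3-(3,4,5-trimethoxyphenyl)chroman-4-one | COc1cc2C(=O)C([Se]c3ccccc3)(c3cc(OC)c(OC)c(OC)c3)COc2cc1OCc1ccccc1
F7 | step 6 | 7-(benzyloxy)-6-methoxy-3-(phenylseleninyl)-3-(3,4,5-trimethoxyphenyl)chroman-4-one (racemic, mixture of diastereomers at selenium) | COc1cc2C(=O)C([Se](=O)c3ccccc3)(c3cc(OC)c(OC)c(OC)c3)COc2cc1OCc1ccccc1
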